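**Retrosynthetic overview**
- Ring B (pyran) is closed last: the C4a–C4 bond comes from a blue-light copper-acetylide coupling of a ring-A β-iodo enone (fragment A) with a side-chain enyne (fragment B), followed by 6-endo closure of O2–C3 and desilylation.
- Fragment A: 2-chloro-1,3-dione by a one-carbon (ClCH2Li) annulation across an acylal ester and a methyl ester; C8a by Fráter–Seebach alkoxymethylation; C7/C8 by a Seebach dioxolanone aldol from L-lactic acid.
- Fragment B: chelation-controlled diynyl addition to cis-2-acetyl-3-methyloxolane, then trans-hydroalumination; the oxolane comes from (S)-α-methyl-γ-butyrolactone via a Z-alkenol and directed epoxidation–cyclization.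
- Ring order: oxolane (fragment B) and carbocycle A (fragment A) in parallel, pyran ring B last.

Assumption: (S)-α-methyl-γ-butyrolactone and (S)-lactic acid are bought as single enantiomers and supply all chirality; the core uses isochromene numbering (O2, C1, C3 to C8a) and the side chain C1′ to C7′ (C4′ and C5′ are oxolane C2 and C3).

**Route**

Step 1
Reactants: 1 (S)-lactic acid; 2 pivalaldehyde
Product: 3 (2S,5S)-2-tert-butyl-5-methyl-1,3-dioxolan-4-one
Conditions: TsOH·H2O (cat.), H2SO4 (cat.), pentane, reflux, Dean–Stark; recryst. pentane/Et2O, −78 °C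
Reagents that add atoms: none
Why: Acid-catalysed acetalization (Seebach dioxolanone formation) keeps the lactate stereocentre and sets the cis acetal carbon under thermodynamic control, upgraded by crystallization.

Step 2
Reactants: 3 (2S,5S)-2-tert-butyl-5-methyl-1,3-dioxolan-4-one; 4 3,3-dimethoxypropanal
Product: 5 (2S,5R)-2-tert-butyl-5-[(1R)-1-hydroxy-3,3-dimethoxypropyl]-5-methyl-1,3-dioxolan-4-one
Conditions: LiN(i-Pr)2, THF, −78 °C; 4, −78 °C; AcOH quench at −78 °C
Reagents that add atoms: none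
Why: Seebach aldol with self-regeneration of the stereocentre: the enolate is attacked anti to tert-butyl (C7, net retention) and a Zimmerman–Traxler chair with the aldehyde chain equatorial sets C8 in the 7,8-anti sense (later cis-diol), the minor C8 epimer being removed by chromatography.

Step 3
Reactants: 5 (2S,5R)-2-tert-butyl-5-[(1R)-1-hydroxy-3,3-dimethoxypropyl]-5-methyl-1,3-dioxolan-4-one
Product: 6 methyl (3R)-3-[(2S,4R)-2-tert-butyl-4-methyl-5-oxo-1,3-dioxolan-4-yl]-3-hydroxypropanoate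
Conditions: O3, EtOAc, −78 °C; N2 purge
Reagents that add atoms: ozone, [O-][O+]=O
Why: Deslongchamps ozone oxidation of the dimethyl acetal C–H (hydrotrioxide collapse) gives the methyl ester without touching a stereocentre, the hindered acylal C–H of the dioxolanone being much less reactive.

Step 4
Reactants: 6 methyl (3R)-3-[(2S,4R)-2-tert-butyl-4-methyl-5-oxo-1,3-dioxolan-4-yl]-3-hydroxypropanoate; 7 4-methoxybenzyl chloromethyl ether
Product: 9 methyl (2S,3R)-3-[(2S,4R)-2-tert-butyl-4-methyl-5-oxo-1,3-dioxolan-4-yl]-2-{[(4-methoxyphenyl)methoxy]methyl}-3-[(triethylsilyl)oxy]propanoate, via free C8 alcohol 8 (not isolated)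
Conditions: LiN(i-Pr)2 (2.2 equiv), THF, −78 to −40 °C; 7, −78 to −30 °C; then Et3SiCl, DMPU, −30 °C to rt
Reagents that add atoms: chlorotriethylsilane, CC[Si](Cl)(CC)CC
Why: Fráter–Seebach alkylation: the lithium-chelated alkoxide–enolate dianion is alkoxymethylated on the face anti to the C7 substituent of C8 (2,3-anti, sets C8a with C1 cis to O8 in the later ring), and the alkoxide is silylated in the same flask.

Step 5
Reactants: 9 methyl (2S,3R)-3-[(2S,4R)-2-tert-butyl-4-methyl-5-oxo-1,3-dioxolan-4-yl]-2-{[(4-methoxyphenyl)methoxy]methyl}-3-[(triethylsilyl)oxy]propanoate; 10 chloroiodomethane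
Product: 12 (4S,5R,6R)-2-chloro-3,6-dihydroxy-4-{[(4-methoxyphenyl)methoxy]methyl}-6-methyl-5-[(triethylsilyl)oxy]cyclohex-2-en-1-one, via chloromethyl ketone 11 (not isolated)
Conditions: 10, MeLi·LiBr, THF/Et2O, −78 °C; then LiN(SiMe3)2 (2.5 equiv), −78 to 0 °C; AcOH
Reagents that add atoms: none
Why: Halomethyllithium homologation of the acylal-activated ester to an α-chloro ketone (Kowalski-type, pivalaldehyde lost) followed by intramolecular Claisen (Dieckmann-type) condensation of the chloro enolate onto the methyl ester closes ring A as the 2-chloro-1,3-dione (the same dione forms if the carbenoid attacks the methyl ester first), the three stereocentres being spectators.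

Step 6
Reactants: 12 (4S,5R,6R)-2-chloro-3,6-dihydroxy-4-{[(4-methoxyphenyl)methoxy]methyl}-6-methyl-5-[(triethylsilyl)oxy]cyclohex-2-en-1-one
Product: 13 (4S,5R,6R)-2-chloro-6-hydroxy-3-iodo-4-{[(4-methoxyphenyl)methoxy]methyl}-6-methyl-5-[(triethylsilyl)oxy]cyclohex-2-en-1-one
Conditions: PPh3, I2, Et3N, MeCN, rt
Reagents that add atoms: iodine, II
Why: Piers β-iodo enone synthesis (oxyphosphonium activation then addition–elimination by iodide) occurs at the less hindered enol oxygen, so the carbonyl next to the quaternary C7 is kept and iodine ends up on C4a.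

Step 7
Reactants: 13 (4S,5R,6R)-2-chloro-6-hydroxy-3-iodo-4-{[(4-methoxyphenyl)methoxy]methyl}-6-methyl-5-[(triethylsilyl)oxy]cyclohex-2-en-1-one
Product: 14 (4S,5R,6R)-2-chloro-6-hydroxy-4-(hydroxymethyl)-3-iodo-6-methyl-5-[(triethylsilyl)oxy]cyclohex-2-en-1-one
Conditions: DDQ, CH2Cl2/pH 7 buffer (10:1), 0 °C
Reagents that add atoms: none
Why: Oxidative cleavage of the 4-methoxybenzyl ether (benzylic hydride abstraction, hydrolysis of the oxocarbenium ion) frees the C1 hydroxyl while the silyl ether, vinyl iodide and tertiary alcohol are inert.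

Step 8
Reactants: 15 (S)-α-methyl-γ-butyrolactone [(3S)-3-methyloxolan-2-one]
Product: 16 (3S)-3-methyloxolan-2-ol (anomer mixture)
Conditions: i-Bu2AlH, CH2Cl2, −78 °C; Rochelle salt work-up
Reagents that add atoms: none
Why: Partial reduction of the lactone to the lactol (the tetrahedral aluminate survives at −78 °C) leaves the methyl-bearing stereocentre untouched.

Step 9
Reactants: 16 (3S)-3-methyloxolan-2-ol; 17 ethyltriphenylphosphonium bromide
Product: 18 (3S,4Z)-3-methylhex-4-en-1-ol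
Conditions: 17, KN(SiMe3)2 (2.2 equiv each), THF, 0 °C; then 16, −78 °C to rt
Reagents that add atoms: none
Why: Salt-free Wittig olefination of the open hydroxy aldehyde with a non-stabilized ylide gives the Z alkene through the kinetic cis-oxaphosphetane, and low temperature preserves the α-stereocentre.

Step 10
Reactants: 18 (3S,4Z)-3-methylhex-4-en-1-ol
Product: 20 (1R)-1-[(2R,3S)-3-methyloxolan-2-yl]ethan-1-ol, via cis epoxy alcohol 19 (not isolated)
Conditions: VO(acac)2 (5 mol %), t-BuOOH (1.5 equiv), CH2Cl2, rt; then CSA (cat.)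
Reagents that add atoms: tert-butyl hydroperoxide, CC(C)(C)OO
Why: Kishi-type hydroxyl-directed vanadium epoxidation–cyclization: in the allylic-strain-minimized conformer (C5′–H eclipsing the Z alkene) the vanadate ester delivers oxygen to the face bearing the hydroxyethyl arm, and 5-exo epoxide opening with inversion gives the 2,3-cis oxolane (sets C4′ from the bought C5′).

Step 11
Reactants: 20 (1R)-1-[(2R,3S)-3-methyloxolan-2-yl]ethan-1-ol
Product: 21 1-[(2R,3S)-3-methyloxolan-2-yl]ethan-1-one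
Conditions: Dess–Martin periodinane, pyridine, CH2Cl2, 0 °C to rt
Reagents that add atoms: none
Why: Dess–Martin oxidation under buffered, non-enolizing conditions gives the methyl ketone without epimerizing the cis α-alkoxy centre.

Step 12
Reactants: 21 1-[(2R,3S)-3-methyloxolan-2-yl]ethan-1-one; 22 1,4-bis(trimethylsilyl)buta-1,3-diyne
Product: 24 (2R)-2-[(2R,3S)-3-methyloxolan-2-yl]hexa-3,5-diyn-2-ol, via silylated diynol 23 (not isolated)
Conditions: 22, MeLi·LiBr, THF, rt; MgBr2·OEt2, Et2O/CH2Cl2, 0 °C; 21, −78 °C; then K2CO3 (cat.), MeOH, rt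
Reagents that add atoms: none
Why: Cram-chelate-controlled alkynylation (magnesium bridges the ketone and ring oxygens, attack from the face of the oxolane C2–H) sets the tertiary carbinol as R, and methanolysis then removes the alkynyl silane.

Step 13
Reactants: 24 (2R)-2-[(2R,3S)-3-methyloxolan-2-yl]hexa-3,5-diyn-2-ol
Product: 25 (2R,3E)-2-[(2R,3S)-3-methyloxolan-2-yl]hex-3-en-5-yn-2-ol
Conditions: NaAlH2(OCH2CH2OMe)2, THF, 0 °C to rt; Rochelle salt work-up
Reagents that add atoms: none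
Why: Alkoxide-directed trans-hydroalumination of the propargylic triple bond followed by protonolysis gives the E enyne, the distal alkyne having no directing group and staying intact.

Step 14
Reactants: 14 (4S,5R,6R)-2-chloro-6-hydroxy-4-(hydroxymethyl)-3-iodo-6-methyl-5-[(triethylsilyl)oxy]cyclohex-2-en-1-one; 25 (2R,3E)-2-[(2R,3S)-3-methyloxolan-2-yl]hex-3-en-5-yn-2-ol
Product: 27 (7R,8R,8aS)-5-chloro-7-hydroxy-3-{(1E,3R)-3-hydroxy-3-[(2R,3S)-3-methyloxolan-2-yl]but-1-en-1-yl}-7-methyl-8-[(triethylsilyl)oxy]-1,7,8,8a-tetrahydro-6H-isochromen-6-one, via ynenone 26 (not isolated)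
Conditions: CuCl (10 mol %), Cs2CO3 (2 equiv), MeCN, blue LEDs (450 nm), rt, Ar
Reagents that add atoms: none
Why: Proposed new method: the copper acetylide formed from 25, CuCl and Cs2CO3 is excited by blue light and transfers an electron to the easily reduced β-iodo enone 14, the vinyl radical released on C–I cleavage is captured at copper and reductive elimination forges the C4a–C4 bond of ynenone 26, after which the same monovalent copper/carbonate medium promotes 6-endo-dig 1,6-oxa-Michael addition of the C1 hydroxyl to close ring B with no stereocentre touched (O8 is silylated so only O1 can form the six-membered ring); the closest known chemistry is the visible-light copper-acetylide Sonogashira-type coupling of aryl halides combined with base- or coinage-metal-promoted cycloisomerization of 2-alkynyl enones to pyrans.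

Step 15
Reactants: 27 (7R,8R,8aS)-5-chloro-7-hydroxy-3-{(1E,3R)-3-hydroxy-3-[(2R,3S)-3-methyloxolan-2-yl]but-1-en-1-yl}-7-methyl-8-[(triethylsilyl)oxy]-1,7,8,8a-tetrahydro-6H-isochromen-6-one
Product: 28 (7R,8R,8aS)-5-chloro-7,8-dihydroxy-3-{(1E,3R)-3-hydroxy-3-[(2R,3S)-3-methyloxolan-2-yl]but-1-en-1-yl}-7-methyl-1,7,8,8a-tetrahydro-6H-isochromen-6-one
Conditions: HF·pyridine, pyridine, THF, 0 °C
Reagents that add atoms: none
Why: Buffered fluoride desilylation removes the triethylsilyl ether while sparing the acid-sensitive dienol ether, the α-ketol and the tertiary allylic alcohol.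

**Compound list**

1 | (S)-lactic acid | C[C@H](O)C(=O)O | starting material
2 | pivalaldehyde | CC(C)(C)C=O | starting material
3 | (2S,5S)-2-tert-butyl-5-methyl-1,3-dioxolan-4-one | C[C@@H]1O[C@H](C(C)(C)C)OC1=O | intermediate
4 | 3,3-dimethoxypropanal | COC(CC=O)OC | starting material
5 | (2S,5R)-2-tert-butyl-5-[(1R)-1-hydroxy-3,3-dimethoxypropyl]-5-methyl-1,3-dioxolan-4-one | COC(OC)C[C@@H](O)[C@@]1(C)O[C@H](C(C)(C)C)OC1=O | intermediate
6 | methyl (3R)-3-[(2S,4R)-2-tert-butyl-4-methyl-5-oxo-1,3-dioxolan-4-yl]-3-hydroxypropanoate | COC(=O)C[C@@H](O)[C@@]1(C)O[C@H](C(C)(C)C)OC1=O | intermediate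
7 | 4-methoxybenzyl chloromethyl ether | COc1ccc(COCCl)cc1 | starting material
8 | methyl (2S,3R)-3-[(2S,4R)-2-tert-butyl-4-methyl-5-oxo-1,3-dioxolan-4-yl]-3-hydroxy-2-{[(4-methoxyphenyl)methoxy]methyl}propanoate (not isolated) | COC(=O)[C@@H](COCc1ccc(OC)cc1)[C@@H](O)[C@@]1(C)O[C@H](C(C)(C)C)OC1=O | intermediate
9 | methyl (2S,3R)-3-[(2S,4R)-2-tert-butyl-4-methyl-5-oxo-1,3-dioxolan-4-yl]-2-{[(4-methoxyphenyl)methoxy]methyl}-3-[(triethylsilyl)oxy]propanoate | COC(=O)[C@@H](COCc1ccc(OC)cc1)[C@@H](O[Si](CC)(CC)CC)[C@@]1(C)O[C@H](C(C)(C)C)OC1=O | intermediate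
10 | chloroiodomethane | ClCI | starting material
11 | methyl (2S,3R,4R)-6-chloro-4-hydroxy-2-{[(4-methoxyphenyl)methoxy]methyl}-4-methyl-5-oxo-3-[(triethylsilyl)oxy]hexanoate (not isolated) | COC(=O)[C@@H](COCc1ccc(OC)cc1)[C@@H](O[Si](CC)(CC)CC)[C@@](C)(O)C(=O)CCl | intermediate
12 | (4S,5R,6R)-2-chloro-3,6-dihydroxy-4-{[(4-methoxyphenyl)methoxy]methyl}-6-methyl-5-[(triethylsilyl)oxy]cyclohex-2-en-1-one | O=C1C(Cl)=C(O)[C@@H](COCc2ccc(OC)cc2)[C@@H](O[Si](CC)(CC)CC)[C@@]1(C)O | intermediate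
13 | (4S,5R,6R)-2-chloro-6-hydroxy-3-iodo-4-{[(4-methoxyphenyl)methoxy]methyl}-6-methyl-5-[(triethylsilyl)oxy]cyclohex-2-en-1-one | O=C1C(Cl)=C(I)[C@@H](COCc2ccc(OC)cc2)[C@@H](O[Si](CC)(CC)CC)[C@@]1(C)O | intermediate
14 | (4S,5R,6R)-2-chloro-6-hydroxy-4-(hydroxymethyl)-3-iodo-6-methyl-5-[(triethylsilyl)oxy]cyclohex-2-en-1-one | O=C1C(Cl)=C(I)[C@@H](CO)[C@@H](O[Si](CC)(CC)CC)[C@@]1(C)O | intermediate
15 | (S)-α-methyl-γ-butyrolactone, (3S)-3-methyloxolan-2-one | C[C@H]1CCOC1=O | starting material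
16 | (3S)-3-methyloxolan-2-ol | C[C@H]1CCOC1O | intermediate
17 | ethyltriphenylphosphonium bromide | CC[P+](c1ccccc1)(c1ccccc1)c1ccccc1.[Br-] | starting material
18 | (3S,4Z)-3-methylhex-4-en-1-ol | C/C=C\[C@@H](C)CCO | intermediate
19 | (3S)-3-[(2S,3R)-3-methyloxiran-2-yl]butan-1-ol (not isolated) | C[C@H]1O[C@H]1[C@@H](C)CCO | intermediate
20 | (1R)-1-[(2R,3S)-3-methyloxolan-2-yl]ethan-1-ol | C[C@H]1CCO[C@H]1[C@@H](C)O | intermediate
21 | 1-[(2R,3S)-3-methyloxolan-2-yl]ethan-1-one | C[C@H]1CCO[C@H]1C(C)=O | intermediate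
22 | 1,4-bis(trimethylsilyl)buta-1,3-diyne | C[Si](C)(C)C#CC#C[Si](C)(C)C | starting material
23 | (2R)-2-[(2R,3S)-3-methyloxolan-2-yl]-6-(trimethylsilyl)hexa-3,5-diyn-2-ol (not isolated) | C[C@H]1CCO[C@H]1[C@](C)(O)C#CC#C[Si](C)(C)C | intermediate
24 | (2R)-2-[(2R,3S)-3-methyloxolan-2-yl]hexa-3,5-diyn-2-ol | C[C@H]1CCO[C@H]1[C@](C)(O)C#CC#C | intermediate
25 | (2R,3E)-2-[(2R,3S)-3-methyloxolan-2-yl]hex-3-en-5-yn-2-ol | C[C@H]1CCO[C@H]1[C@](C)(O)/C=C/C#C | intermediate
26 | (4S,5R,6R)-2-chloro-6-hydroxy-4-(hydroxymethyl)-3-{(3E,5R)-5-hydroxy-5-[(2R,3S)-3-methyloxolan-2-yl]hex-3-en-1-yn-1-yl}-6-methyl-5-[(triethylsilyl)oxy]cyclohex-2-en-1-one (not isolated) | C[C@H]1CCO[C@H]1[C@](C)(O)/C=C/C#CC1=C(Cl)C(=O)[C@](C)(O)[C@H](O[Si](CC)(CC)CC)[C@@H]1CO | intermediate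
27 | (7R,8R,8aS)-5-chloro-7-hydroxy-3-{(1E,3R)-3-hydroxy-3-[(2R,3S)-3-methyloxolan-2-yl]but-1-en-1-yl}-7-methyl-8-[(triethylsilyl)oxy]-1,7,8,8a-tetrahydro-6H-isochromen-6-one | C[C@H]1CCO[C@H]1[C@](C)(O)/C=C/C1=CC2=C(Cl)C(=O)[C@](C)(O)[C@H](O[Si](CC)(CC)CC)[C@@H]2CO1 | intermediate
28 | (7R,8R,8aS)-5-chloro-7,8-dihydroxy-3-{(1E,3R)-3-hydroxy-3-[(2R,3S)-3-methyloxolan-2-yl]but-1-en-1-yl}-7-methyl-1,7,8,8a-tetrahydro-6H-isochromen-6-one | C[C@H]1CCO[C@H]1[C@](C)(O)/C=C/C1=CC2=C(Cl)C(=O)[C@](C)(O)[C@H](O)[C@@H]2CO1 | target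

**Step count and risks**

Total steps: 15. Longest linear sequence: 9 (steps 1 to 7, then 14 and 15); the side-chain branch is 6 steps (8 to 13) before the union.

Three steps most likely to fail:

1. Step 14 (the proposed new method). The light-driven copper coupling has not been shown on a β-iodo enone, and conjugate addition of the acetylide or incomplete ring closure may compete. Fallback with known chemistry: it sets out from 14 and 25 and comes back at 27. Sonogashira coupling with PdCl2(PPh3)2 (3 mol %), CuI (5 mol %) and i-Pr2NH in THF at rt gives ynenone 26, this time isolated. AuCl3 (5 mol %) or AgOTf in CH2Cl2 at rt then effects the 6-endo-dig cycloisomerization to 27. This detour makes no compound outside the list (F0).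

2. Step 5. The carbenoid may over-add, and if it attacks the methyl ester first the β-silyloxy ketone can eliminate before ring closure. Fallback: it sets out from 9 and comes back at 12. Crossed Claisen condensation of 9 with the lithium enolate of allyl acetate (LiN(SiMe3)2, THF, −78 °C) gives 1-methyl 7-allyl (2S,3R,4R)-4-hydroxy-2-{[(4-methoxyphenyl)methoxy]methyl}-4-methyl-5-oxo-3-[(triethylsilyl)oxy]heptanedioate F1. KOt-Bu in THF at 0 °C closes the ring (Dieckmann) to allyl (3S,4R,5R)-2,5-dihydroxy-3-{[(4-methoxyphenyl)methoxy]methyl}-5-methyl-6-oxo-4-[(triethylsilyl)oxy]cyclohex-1-ene-1-carboxylate F2. Pd(PPh3)4 with morpholine removes the allyl ester with decarboxylation to give (4S,5R,6R)-3,6-dihydroxy-4-{[(4-methoxyphenyl)methoxy]methyl}-6-methyl-5-[(triethylsilyl)oxy]cyclohex-2-en-1-one F3. N-Chlorosuccinimide in CH2Cl2 at 0 °C chlorinates C5 to give 12.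

3. Step 4. The lithium aldolate may undergo retro-aldol on warming, and the alkoxide can compete for the chloromethyl ether. Fallback: it sets out from 3 and comes back at 9, setting C8a by substrate-controlled hydroboration instead of enolate alkylation. Seebach aldol of 3 (LiN(i-Pr)2, THF, −78 °C) with 2-{[(4-methoxyphenyl)methoxy]methyl}prop-2-enal (C=C(COCc1ccc(OC)cc1)C=O) gives (2S,5R)-2-tert-butyl-5-[(1R)-1-hydroxy-2-{[(4-methoxyphenyl)methoxy]methyl}prop-2-en-1-yl]-5-methyl-1,3-dioxolan-4-one F4. Et3SiOTf with 2,6-lutidine gives its triethylsilyl ether F5. Still-type hydroboration with 9-BBN (anti to the allylic silyloxy group) and NaBO3·4H2O oxidation gives (2S,3R)-3-[(2S,4R)-2-tert-butyl-4-methyl-5-oxo-1,3-dioxolan-4-yl]-2-{[(4-methoxyphenyl)methoxy]methyl}-3-[(triethylsilyl)oxy]propan-1-ol F6. TEMPO/PhI(OAc)2 followed by NaClO2 gives the corresponding propanoic acid F7. Me3SiCHN2 in MeOH/toluene then gives 9.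

**Further compounds**

F0 | step 14 | none | none
F1 | step 5 | 1-methyl 7-allyl (2S,3R,4R)-4-hydroxy-2-{[(4-methoxyphenyl)methoxy]methyl}-4-methyl-5-oxo-3-[(triethylsilyl)oxy]heptanedioate | COC(=O)[C@@H](COCc1ccc(OC)cc1)[C@@H](O[Si](CC)(CC)CC)[C@@](C)(O)C(=O)CC(=O)OCC=C
F2 | step 5 | allyl (3S,4R,5R)-2,5-dihydroxy-3-{[(4-methoxyphenyl)methoxy]methyl}-5-methyl-6-oxo-4-[(triethylsilyl)oxy]cyclohex-1-ene-1-carboxylate | O=C1C(C(=O)OCC=C)=C(O)[C@@H](COCc2ccc(OC)cc2)[C@@H](O[Si](CC)(CC)CC)[C@@]1(C)O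
F3 | step 5 | (4S,5R,6R)-3,6-dihydroxy-4-{[(4-methoxyphenyl)methoxy]methyl}-6-methyl-5-[(triethylsilyl)oxy]cyclohex-2-en-1-one | O=C1C=C(O)[C@@H](COCc2ccc(OC)cc2)[C@@H](O[Si](CC)(CC)CC)[C@@]1(C)O
F4 | step 4 | (2S,5R)-2-tert-butyl-5-[(1R)-1-hydroxy-2-{[(4-methoxyphenyl)methoxy]methyl}prop-2-en-1-yl]-5-methyl-1,3-dioxolan-4-one | C=C(COCc1ccc(OC)cc1)[C@@H](O)[C@@]1(C)O[C@H](C(C)(C)C)OC1=O
F5 | step 4 | (2S,5R)-2-tert-butyl-5-[(1R)-2-{[(4-methoxyphenyl)methoxy]methyl}-1-[(triethylsilyl)oxy]prop-2-en-1-yl]-5-methyl-1,3-dioxolan-4-one | C=C(COCc1ccc(OC)cc1)[C@@H](O[Si](CC)(CC)CC)[C@@]1(C)O[C@H](C(C)(C)C)OC1=O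
F6 | step 4 | (2S,3R)-3-[(2S,4R)-2-tert-butyl-4-methyl-5-oxo-1,3-dioxolan-4-yl]-2-{[(4-methoxyphenyl)methoxy]methyl}-3-[(triethylsilyl)oxy]propan-1-ol | OC[C@@H](COCc1ccc(OC)cc1)[C@@H](O[Si](CC)(CC)CC)[C@@]1(C)O[C@H](C(C)(C)C)OC1=O
F7 | step 4 | (2S,3R)-3-[(2S,4R)-2-tert-butyl-4-methyl-5-oxo-1,3-dioxolan-4-yl]-2-{[(4-methoxyphenyl)methoxy]methyl}-3-[(triethylsilyl)oxy]propanoic acid | OC(=O)[C@@H](COCc1ccc(OC)cc1)[C@@H](O[Si](CC)(CC)CC)[C@@]1(C)O[C@H](C(C)(C)C)OC1=O
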